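(All runs stem from a simulated flask for an exercise; noise was put on by code.)

A ratio of two rates needs no clock: if the target stops because free starting material has gone elsewhere, plateau target over the remainder of the charge equals the rate into target over the rate of the other ways out, and time drops out.

| setting | Wednesday's | Friday's | flask |
|---|---|---|---|
| starting material | 0.016 M | 0.011 M | 0.016 M |
| reagent | 1.3 equiv | 1.3 equiv | 1.30 equiv |
| temperature | 5 °C | −10 °C | 5 °C |
| remark | the very flask that is asked about, followed so far | run made earlier |  |
| time |  |  | 12 h |

- Wednesday's (time / h: target / %): 1.00: 8.3; 3.00: 13.4; 6.00: 20.1; 8.00: 21.1; 12.0: 21.0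
- Friday's (time / h: target / %): 3.00: 3.9; 6.00: 8.8; 10.0: 11.5; 12.0: 9.5; 15.0: 13.9

(each reading ± 1 percentage point)

- larch: at 12 h take out 90% of the target then present, then wait 25 h
- alder: at 12 h raise the temperature by 25 K, then wait 25 h
- oak: at 12 h add reagent, 50.0% of the amount charged, then wait 25 h
- birch: change nothing and wait 25 h more

- target taken out counts as made
- additions bring no volume worth counting

* target, in percent of the starting material first charged, at 12 h
* what to do for the largest gain in target; "none" if nothing gains more than 2 percentage points (larch / alder / oak / birch / none)
* target present, with what was taken out counted in, in percent of the starting material first charged, after alder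
* target present, with what was taken out counted in, in percent of the starting material first charged, after birch

Wednesday's last two readings average 21.1%, which gives 0.267, the plateau odds, target over the rest of the charge, a reading of that moment that stands for a selectivity factor only if the rest has taken the other ways. Friday's last three readings scatter, but their mean of 11.6% gives odds of 0.132, so the odds differ by a factor of 2.03 between the two runs.

One objection is that the two runs differ in both concentration and temperature. Concentration ratio 1.45 could account for part of that factor if the competing way is first order, leaving 1.39 for temperature, whereas a competing way that is also bimolecular would leave the whole factor to temperature. Carried over the rise of 25 K, with 1.67 times the span between the runs, these limits put Wednesday's flask between 31.6% and 46.4%. That holds, however, only if the unseen remainder can still react.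

A stronger objection is that a reversible stall would also flatten the curve, and these readings cannot exclude it. The reckoning here nevertheless commits to the branching view: about 21.1% now and after birch, little from larch, and alder best.

The forecast gives 21.3% now, 21.5% after birch and 23.5% after alder, and chooses larch: “I judge equilibrium more likely”.

The flask gives 20.6% at 12 h, and alder brings the largest gain, 28 percentage points, reaching 48.4%, while birch reaches 24.7%.

    starting material + reagent → intermediate A (k = 0.00181 /M/s, Ea = 47.0 kJ/mol)
    starting material + reagent → target (k = 0.00169 /M/s, Ea = 62.0 kJ/mol)
    reagent → decomposition product (k = 1.64 × 10⁻⁸ /s, Ea = 109 kJ/mol)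
    target ⇌ isomer of the product (K = 0.120, k = 7.34 × 10⁻⁵ /s, Ea = 80.0 kJ/mol, ΔH = −33.0 kJ/mol)
    intermediate A ⇌ intermediate B (K = 2.35, k = 8.38 × 10⁻⁶ /s, Ea = 87.0 kJ/mol, ΔH = −69.0 kJ/mol)
    starting material ⇌ dormant form (K = 11.8, k = 7.47 × 10⁻⁵ /s, Ea = 90.0 kJ/mol, ΔH = −12.0 kJ/mol)
    (constants at 5 °C)

At that time the flask holds 49.3% as dormant form against 2.99% as free starting material. The odds after alder are 0.938, a factor of 3.51 on 0.267, and the same flask left untouched until 120 h stands at 32.7%, odds of 0.486. In the neighbouring flask at 0.064 M, a concentration factor of 4.00, the target reaches 32.8%, so its odds are 0.488, a factor of 1.83 on 0.267.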